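**Plan**

- Retrosynthesis: the acid is cut back to its methyl ester. The O-acetyl bond and the C5–pentenyl bond are cut next, back to a 4-hydroxycyclopentenone. Then C1–C5 and C3–C4 are cut together, giving a methyl ketone enolate and a β-silyl acryloylsilane.
- Enabling feature: the cyclopentenone carries oxygen at C1 and C4 in a 1,3 (aldol-type) relation across C5, and C4 is also bonded to the enone β-carbon C3. C4 is therefore a former ketone carbon, C5 its enolate carbon, and C1–C2–C3 a former acylsilane whose silicon moves to O1 and frees a carbanion at C3.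
- Forward: the acylsilane (four steps) and methyl 9-oxodecanoate are joined in a Brook-mediated [3+2] annulation that makes the only ring. The two silicon helpers are then removed to give the enone, the racemate is resolved, C5 is alkylated and O4 acetylated in one flask, and the ester is cleaved by a lipase.
- Stereochemistry: C4 is formed racemic and resolved through diastereomeric sulfoximine adducts. C5 comes from alkylation of the alkoxide-enolate anti to the lithium alkoxide. The Z alkene is bought in with the allylic bromide.

Key step: step 6

Remark: ring positions are cited with cyclopent-2-en-1-one numbering (C1 carbonyl, C2=C3, C4 the acetoxy-bearing carbon, C5 the pentenyl-bearing carbon); the annulation gives a racemate, so the absolute configuration is introduced by resolution in steps 8 and 9.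

**Route**

Step 1
Reactants: 1 3-(trimethylsilyl)prop-2-yn-1-ol
Product: 2 (2E)-3-(trimethylsilyl)prop-2-en-1-ol
Conditions: NaAlH2(OCH2CH2OCH3)2, Et2O, 0 °C to rt; dilute H2SO4 work-up
Reagents that add atoms: none
Why: Hydroxyl-directed trans-hydroalumination of the propargylic alcohol and protonolysis of the vinylalane (alkyne reduction with an alkoxyaluminium hydride) should give the E-vinylsilane only.

Step 2
Reactants: 2 (2E)-3-(trimethylsilyl)prop-2-en-1-ol
Product: 3 tert-butyldimethyl{[(2E)-3-(trimethylsilyl)prop-2-en-1-yl]oxy}silane
Conditions: t-BuMe2SiCl, imidazole, DMF, rt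
Reagents that add atoms: tert-butyldimethylsilyl chloride, CC(C)(C)[Si](C)(C)Cl
Why: Standard O-silylation of a primary alcohol puts on oxygen the silyl group that is to migrate to carbon in step 3.

Step 3
Reactants: 3 tert-butyldimethyl{[(2E)-3-(trimethylsilyl)prop-2-en-1-yl]oxy}silane
Product: 5 (2E)-1-(tert-butyldimethylsilyl)-3-(trimethylsilyl)prop-2-en-1-ol (racemic), via lithiated allyl silyl ether 4 (not isolated)
Conditions: s-BuLi, THF, -78 to -40 °C; AcOH, -78 °C
Reagents that add atoms: none
Why: Deprotonation at the allylic carbon next to oxygen gives an oxygen-substituted allyl anion in which silicon shifts from oxygen to carbon (retro-Brook rearrangement, 1,2-silyl shift) driven by formation of the lithium alkoxide; the new carbinol centre is racemic and is removed in step 4.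

Step 4
Reactants: 5 (2E)-1-(tert-butyldimethylsilyl)-3-(trimethylsilyl)prop-2-en-1-ol
Product: 6 (2E)-1-(tert-butyldimethylsilyl)-3-(trimethylsilyl)prop-2-en-1-one
Conditions: (COCl)2, DMSO, CH2Cl2, -78 °C; Et3N, -78 to 0 °C
Reagents that add atoms: none
Why: Swern oxidation converts the α-silyl carbinol into the acylsilane under cold, non-acidic conditions that the acylsilane and the vinylsilane should tolerate.

Step 5
Reactants: 7 methyl dec-9-enoate
Product: 8 methyl 9-oxodecanoate
Conditions: PdCl2 (cat.), CuCl, O2 (1 atm), DMF/H2O, rt
Reagents that add atoms: water, O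
Why: Tsuji-Wacker oxidation of the terminal alkene (Markovnikov hydroxypalladation, then β-hydride elimination) should give the methyl ketone and leave the ester untouched.

Step 6
Reactants: 8 methyl 9-oxodecanoate; 6 (2E)-1-(tert-butyldimethylsilyl)-3-(trimethylsilyl)prop-2-en-1-one
Product: 11 rac-methyl 8-[(1R,2S)-4-[(tert-butyldimethylsilyl)oxy]-1-hydroxy-2-(trimethylsilyl)cyclopent-3-en-1-yl]octanoate, via lithium enolate 9 (not isolated), via alpha-silyl alkoxide 10 (not isolated)
Conditions: 8, LiN(iPr)2, THF, -80 °C; then 6, THF, -80 to -30 °C; AcOH, -78 °C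
Reagents that add atoms: none
Why: The kinetic methyl-side enolate 9 adds to the carbonyl of acylsilane 6 (forming C1–C5) to give the alpha-silyl alkoxide 10, whose silicon migrates from carbon to oxygen (Brook rearrangement) because the resulting carbanion is an allyl anion stabilised by the siloxy group and by the trimethylsilyl group on its far terminus; that terminus then adds to the ketone carbonyl three atoms away (forming C3–C4), so both ring bonds and the tertiary carbinol arise in one flask. The closest known reaction type is the Brook rearrangement-mediated [3+2] annulation of beta-silyl acryloylsilanes with lithium enolates of alkyl methyl ketones. The cyclopentene closes by a 5-exo-trig addition of the allyl anion terminus to the C=O group (an intramolecular aldol-type closure), and the silyl enol ether double bond is fixed between C1 and C2. Two stereocentres form: the carbinol carbon C4 arises as the racemate because no chiral element is present and is resolved in steps 8 and 9, while the silicon-bearing C3 is assumed cis to the hydroxyl (the E geometry of 6 persists in the allyl anion and the long chain avoids the trimethylsilyl group in the closing transition state); C3 becomes trigonal in step 7, so its configuration does not matter. The step needs enolisation at the methyl group only (secured by LiN(iPr)2 at -80 °C, the ketone CH3 being kinetically more acidic than the chain CH2 and the ester α-CH2), 1,2- rather than 1,4-addition to 6 (secured by the very electrophilic acylsilane carbonyl and the silyl-shielded β-carbon), and ring closure before proton transfer (secured by the five-membered transition state).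

Step 7
Reactants: 11 rac-methyl 8-[(1R,2S)-4-[(tert-butyldimethylsilyl)oxy]-1-hydroxy-2-(trimethylsilyl)cyclopent-3-en-1-yl]octanoate
Product: 13 methyl 8-(1-hydroxy-4-oxocyclopent-2-en-1-yl)octanoate (racemic), via alpha-bromo beta-silyl ketone 12 (not isolated)
Conditions: NBS, THF, -78 to 0 °C; then Bu4NF, THF, 0 °C
Reagents that add atoms: none
Why: Bromination of the regiodefined silyl enol ether gives the α-bromo-β-silyl ketone 12, and fluoride attack at silicon triggers anti β-elimination of bromide (desilylbromination, the unmasking of a β-silyl ketone), which should place the enone double bond only between C2 and C3 and remove both silicon helpers without touching the carbinol centre.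

Step 8
Reactants: 13 methyl 8-(1-hydroxy-4-oxocyclopent-2-en-1-yl)octanoate (racemic); 14 (S)-N,S-dimethyl-S-phenylsulfoximine
Product: 16 methyl 8-[(1R,4S)-1,4-dihydroxy-4-{[(S)-N-methyl-S-phenylsulfonimidoyl]methyl}cyclopent-2-en-1-yl]octanoate, via lithiated sulfoximine 15 (not isolated)
Conditions: 14, n-BuLi, THF, 0 °C; then 13, -78 °C (2.2 equiv of 15); aq. NH4Cl; separation of the diastereomers on silica gel
Reagents that add atoms: none
Why: Reversible 1,2-addition of the enantiopure sulfoximine carbanion to the enone carbonyl turns the two enantiomers of 13 into diastereomeric β-hydroxy sulfoximines that can be separated by chromatography (resolution through covalent diastereomers); the temporary carbinol centre is expected to form by attack anti to the lithium alkoxide at C4, and any epimer at this centre from the same enantiomer can be pooled because step 9 erases it.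

Step 9
Reactants: 16 methyl 8-[(1R,4S)-1,4-dihydroxy-4-{[(S)-N-methyl-S-phenylsulfonimidoyl]methyl}cyclopent-2-en-1-yl]octanoate
Product: 17 methyl 8-[(1R)-1-hydroxy-4-oxocyclopent-2-en-1-yl]octanoate
Conditions: toluene, 110 °C
Reagents that add atoms: none
Why: Thermal retro-addition of the β-hydroxy sulfoximine regenerates the ketone and the recoverable auxiliary under neutral conditions, so the carbinol centre should keep the configuration selected in step 8.

Step 10
Reactants: 17 methyl 8-[(1R)-1-hydroxy-4-oxocyclopent-2-en-1-yl]octanoate; 18 (2Z)-1-bromopent-2-ene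
Product: 21 methyl 8-[(1S,5R)-1-(acetyloxy)-4-oxo-5-[(2Z)-pent-2-en-1-yl]cyclopent-2-en-1-yl]octanoate, via dilithium alkoxide-dienolate 19 (not isolated), via alkylated lithium alkoxide 20 (not isolated)
Conditions: LiN(iPr)2 (2.1 equiv), THF, -78 °C; DMPU, 18, -78 to -40 °C; then Ac2O, -78 to -20 °C; pH 7 phosphate buffer
Reagents that add atoms: acetic anhydride, CC(=O)OC(C)=O
Why: The alkoxide-enolate 19, in which the oxide cannot leave and so cannot eliminate to a cyclopentadienone, should be alkylated at C5 by the allylic bromide on the face anti to the solvated lithium alkoxide, as in the trans-selective alkylation of β-hydroxy ester and lactone dianions (Frater-Seebach type enolate alkylation), which sets C5 as R with the pentenyl group cis to the chain, and the tertiary lithium alkoxide 20 is then O-acetylated in the same flask so that the hindered alcohol needs no separate esterification next to the epimerisable centre.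

Step 11
Reactants: 21 methyl 8-[(1S,5R)-1-(acetyloxy)-4-oxo-5-[(2Z)-pent-2-en-1-yl]cyclopent-2-en-1-yl]octanoate
Product: 22 8-[(1S,5R)-1-(acetyloxy)-4-oxo-5-[(2Z)-pent-2-en-1-yl]cyclopent-2-en-1-yl]octanoic acid
Conditions: Candida antarctica lipase B (immobilised), pH 7.0 phosphate buffer/acetone, 30 °C
Reagents that add atoms: water, O
Why: A lipase (carboxylic ester hydrolase) should cleave the unhindered primary methyl ester at neutral pH while the tertiary acetate is too hindered for the active site, which avoids hydroxide that would epimerise C5 and eliminate or hydrolyse the acetate (enzymatic ester hydrolysis, no stereocentre touched).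

**Compound list**

1 | 3-(trimethylsilyl)prop-2-yn-1-ol | C[Si](C)(C)C#CCO | starting material
2 | (2E)-3-(trimethylsilyl)prop-2-en-1-ol | C[Si](C)(C)/C=C/CO | intermediate
3 | tert-butyldimethyl{[(2E)-3-(trimethylsilyl)prop-2-en-1-yl]oxy}silane | C[Si](C)(C)/C=C/CO[Si](C)(C)C(C)(C)C | intermediate
4 | {(2E)-1-[(tert-butyldimethylsilyl)oxy]-3-(trimethylsilyl)prop-2-en-1-yl}lithium | C[Si](C)(C)/C=C/C([Li])O[Si](C)(C)C(C)(C)C | intermediate
5 | (2E)-1-(tert-butyldimethylsilyl)-3-(trimethylsilyl)prop-2-en-1-ol (racemic) | C[Si](C)(C)/C=C/C(O)[Si](C)(C)C(C)(C)C | intermediate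
6 | (2E)-1-(tert-butyldimethylsilyl)-3-(trimethylsilyl)prop-2-en-1-one | C[Si](C)(C)/C=C/C(=O)[Si](C)(C)C(C)(C)C | intermediate
7 | methyl dec-9-enoate | C=CCCCCCCCC(=O)OC | starting material
8 | methyl 9-oxodecanoate | CC(=O)CCCCCCCC(=O)OC | intermediate
9 | methyl 9-(lithiooxy)dec-9-enoate | C=C(O[Li])CCCCCCCC(=O)OC | intermediate
10 | methyl (12E)-11-(tert-butyldimethylsilyl)-11-(lithiooxy)-9-oxo-13-(trimethylsilyl)tridec-12-enoate (racemic) | COC(=O)CCCCCCCC(=O)CC(O[Li])([Si](C)(C)C(C)(C)C)/C=C/[Si](C)(C)C | intermediate
11 | rac-methyl 8-[(1R,2S)-4-[(tert-butyldimethylsilyl)oxy]-1-hydroxy-2-(trimethylsilyl)cyclopent-3-en-1-yl]octanoate (hydroxyl cis to trimethylsilyl; enantiomer of the later series drawn) | COC(=O)CCCCCCC[C@@]1(O)CC(O[Si](C)(C)C(C)(C)C)=C[C@@H]1[Si](C)(C)C | intermediate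
12 | rac-methyl 8-[(1R,2R,3R)-3-bromo-1-hydroxy-4-oxo-2-(trimethylsilyl)cyclopentyl]octanoate (bromine trans to trimethylsilyl; enantiomer of the later series drawn) | COC(=O)CCCCCCC[C@@]1(O)CC(=O)[C@@H](Br)[C@@H]1[Si](C)(C)C | intermediate
13 | methyl 8-(1-hydroxy-4-oxocyclopent-2-en-1-yl)octanoate (racemic) | COC(=O)CCCCCCCC1(O)CC(=O)C=C1 | intermediate
14 | (S)-N,S-dimethyl-S-phenylsulfoximine | C[S@@](=O)(=NC)c1ccccc1 | starting material
15 | (S)-[(N-methyl-S-phenylsulfonimidoyl)methyl]lithium | [Li]C[S@@](=O)(=NC)c1ccccc1 | intermediate
16 | methyl 8-[(1R,4S)-1,4-dihydroxy-4-{[(S)-N-methyl-S-phenylsulfonimidoyl]methyl}cyclopent-2-en-1-yl]octanoate | COC(=O)CCCCCCC[C@@]1(O)C[C@@](O)(C[S@@](=O)(=NC)c2ccccc2)C=C1 | intermediate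
17 | methyl 8-[(1R)-1-hydroxy-4-oxocyclopent-2-en-1-yl]octanoate | COC(=O)CCCCCCC[C@@]1(O)CC(=O)C=C1 | intermediate
18 | (2Z)-1-bromopent-2-ene | CC/C=C\CBr | starting material
19 | methyl 8-[(1S)-1,4-bis(lithiooxy)cyclopenta-2,4-dien-1-yl]octanoate | C1=C(O[Li])C=C[C@]1(CCCCCCCC(=O)OC)O[Li] | intermediate
20 | methyl 8-[(1S,5R)-1-(lithiooxy)-4-oxo-5-[(2Z)-pent-2-en-1-yl]cyclopent-2-en-1-yl]octanoate | CC/C=C\C[C@H]1C(=O)C=C[C@]1(CCCCCCCC(=O)OC)O[Li] | intermediate
21 | methyl 8-[(1S,5R)-1-(acetyloxy)-4-oxo-5-[(2Z)-pent-2-en-1-yl]cyclopent-2-en-1-yl]octanoate | CC/C=C\C[C@H]1C(=O)C=C[C@]1(CCCCCCCC(=O)OC)OC(C)=O | intermediate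
22 | 8-[(1S,5R)-1-(acetyloxy)-4-oxo-5-[(2Z)-pent-2-en-1-yl]cyclopent-2-en-1-yl]octanoic acid | CC/C=C\C[C@H]1C(=O)C=C[C@]1(CCCCCCCC(=O)O)OC(C)=O | target

**Step count and risks**

Total step count: 11. Longest linear sequence: 10 steps (steps 1 to 4, then 6 to 11); step 5 is a one-step side branch.

Steps most likely to fail:

First, the C5 alkylation in step 10. The facial selectivity of the alkoxide-enolate may be low or reversed, and proton exchange between product and enolate may erode the kinetically set C5 centre toward the more stable epimer. The fallback sets C5 by kinetic protonation and not by the face of C-alkylation. It sets out from 17: the dianion is alkylated with 18 as before but quenched with aqueous NH4Cl, and the C5 epimer methyl 8-[(1S,5S)-1-hydroxy-4-oxo-5-[(2Z)-pent-2-en-1-yl]cyclopent-2-en-1-yl]octanoate F1 is isolated. F1 is converted again into its alkoxide-enolate with LiN(iPr)2 (2.1 equiv) at -78 °C and protonated at that temperature with 2,6-di-tert-butyl-4-methylphenol. The proton should enter on the face that the carbon electrophile preferred, which gives methyl 8-[(1S,5R)-1-hydroxy-4-oxo-5-[(2Z)-pent-2-en-1-yl]cyclopent-2-en-1-yl]octanoate F2. Acetylation of F2 with Ac2O and catalytic Sc(OTf)3 in MeCN at -20 °C comes back to 21.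

Second, the resolution in step 8. The sulfoximine carbanion may act as a base at C5 in place of adding to the carbonyl, or the diastereomeric adducts may not separate cleanly on silica gel. The fallback sets out from 13 and separates the enantiomers directly by preparative supercritical-fluid chromatography on a cellulose tris(3,5-dimethylphenylcarbamate) stationary phase. This comes back to the route at 17, replaces steps 8 and 9, and makes no new compound (F0).

Third, the silyl migration in step 3. The alkyllithium may add to the vinylsilane in place of removing the allylic proton, or silicon may migrate to the far end of the allyl anion. The fallback generates the same carbanion by tin-lithium exchange and sets out from 2. Oxidation with MnO2 in CH2Cl2 gives (2E)-3-(trimethylsilyl)prop-2-enal F3. Addition of Bu3SnLi at -78 °C and trapping of the alkoxide with t-BuMe2SiCl gives tributyl{(2E)-1-[(tert-butyldimethylsilyl)oxy]-3-(trimethylsilyl)prop-2-en-1-yl}stannane F4. n-BuLi in THF at -78 °C then effects tin-lithium exchange and the retro-Brook shift, which comes back to the route at 5.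

Further compounds
F1 | step 10 | methyl 8-[(1S,5S)-1-hydroxy-4-oxo-5-[(2Z)-pent-2-en-1-yl]cyclopent-2-en-1-yl]octanoate | CC/C=C\C[C@@H]1C(=O)C=C[C@]1(CCCCCCCC(=O)OC)O
F2 | step 10 | methyl 8-[(1S,5R)-1-hydroxy-4-oxo-5-[(2Z)-pent-2-en-1-yl]cyclopent-2-en-1-yl]octanoate | CC/C=C\C[C@H]1C(=O)C=C[C@]1(CCCCCCCC(=O)OC)O
F0 | step 8 | none | none
F3 | step 3 | (2E)-3-(trimethylsilyl)prop-2-enal | C[Si](C)(C)/C=C/C=O
F4 | step 3 | tributyl{(2E)-1-[(tert-butyldimethylsilyl)oxy]-3-(trimethylsilyl)prop-2-en-1-yl}stannane | CCCC[Sn](CCCC)(CCCC)C(O[Si](C)(C)C(C)(C)C)/C=C/[Si](C)(C)C
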